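The easy step comes first: in the blue flask Q is followed down, and by 4.00 min nearly all of it has been used while J has climbed to 39.0%.

| flask | Q | L | temperature | remark | time |
|---|---|---|---|---|---|
| blue | 1 M | 1.8 M | 25 °C | the very flask that is asked about, followed so far |  |
| green | 1 M | 1.2 M | 10 °C | run made earlier |  |
| flask | 1.0 M | 1.80 M | 25 °C |  | 20 min |

- blue (time / min: J / %, Q / %): 1.50: 27.4, 7.1; 2.50: 35.2, 1.8; 4.00: 39.0, 1.1; 6.00: 39.4, 0.4; 8.00: 38.7, 0.1; 12.0: 38.9, 2.8; 20.0: 36.7, 0
- green (time / min: J / %, Q / %): 0.333: 0.5, 85.9; 0.500: 0, 80.7; 0.667: 2.1, 75.2; 1.00: 2.7, 62.4; 2.00: 7.4, 37.7; 3.00: 11.8, 23.6; 4.00: 15.5, 14.6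

(readings scatter by 1 percentage point)

- Monday's: change nothing and wait 10 min more
- Sunday's: at 20 min raise the temperature by 15 K, then wait 10 min
- Saturday's: at 20 min take out 90% of the J then present, then wait 10 min

- J taken out counts as made
- the numbers in the tables scatter with a standard deviation of 1 percentage point

* J, in percent of the Q first charged, at 20 min
* the option that brings most further J ("none" if no option brings more than 2 percentage points) (Monday's / Sunday's / Saturday's / none)
* J present, with what was taken out counted in, in percent of the Q first charged, after Monday's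
* J present, with what was taken out counted in, in percent of the Q first charged, after Sunday's

Each molecule of Q comes to a fork: it ends as J or it ends elsewhere. The J readings of the blue flask from 4.00 min to 12.0 min average 39.0%, and this is the passing chance p (the selectivity for J), the share of used Q that ends as J. The blue reading at 20.0 min, 36.7%, lies 2.3 points below p against a scatter of 1 point, so this reckoning puts J between the two, near 37.9%. With Q read at 0%, below the scatter of 1 point, waiting or heating has no measured Q to send to the fork, so Monday's and Sunday's should stay at or below that figure. Saturday's can draw on forms past the fork if J stands in balance with them, so this reckoning names Saturday's as best.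

The forecast gives 38.5% at 20 min, 38.4% after Monday's, 40% after Sunday's and Saturday's as best, holding that “Removing J should re-equilibrate the intermediate”.

The blue flask gives 36.5% at 20 min, 35.4% after Monday's and 33.2% after Sunday's, and Saturday's is best, adding 5.7 points.

    Q + L ⇌ G + X (K = 1.00, k = 0.0140 M⁻¹ s⁻¹, Ea = 47.0 kJ mol⁻¹, ΔH = −33.0 kJ mol⁻¹)
    X + L ⇌ G + J (K = 40.0, k = 0.0160 M⁻¹ s⁻¹, Ea = 60.0 kJ mol⁻¹, ΔH = 16.0 kJ mol⁻¹)
    J + L ⇌ G + E (K = 0.120, k = 0.0260 M⁻¹ s⁻¹, Ea = 56.0 kJ mol⁻¹, ΔH = 3.00 kJ mol⁻¹)
    G + Q → Z (k = 0.0530 M⁻¹ s⁻¹, Ea = 39.0 kJ mol⁻¹)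
    (constants at 25 °C)

J in the blue flask at 20 min stands 2.5 points below the p read from the readings. Of the 63.5% of the Q not in J in the blue flask at 20.0 min, Z holds 54.8% and E 8.26%. In the neighbour flask charged with cQ = 0.40 M and otherwise alike, p gives 39.0% as J, but that flask holds 46.0% at 20.0 min, which is 7 points above p.

The runs come from a simulation from invented constants, and the scatter is random.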